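**Retrosynthetic overview** (chroman numbering of the target: O1, C2, C3, C4, C4a, C5–C8, C8a)

1. The target comes from LiOH opening of a (4R)-dihydrocoumarin lactone, itself from a CuH asymmetric 1,4-reduction of a pyrano[2,3-f]coumarin; the coumarin pyranone is a temporary ring that masks the C5–OH and the CH2CO2H arm.
2. Key disconnection: the dihydropyran ring O1–C2–C3–C4–C4a–C8a is cut at C4–C4a and closed by a one-pot 9-BBN hydroboration/intramolecular B-alkyl Suzuki–Miyaura coupling of an aryl bromide carrying an ortho (S)-3-methylbut-3-en-2-yl ether. C3 is set in that step; C2 comes from Mitsunobu inversion of the (R)-alcohol.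
3. Enabling feature: C4a is the aromatic carbon between the oxygen-bearing C5 and C8a, so a bromine there lies ortho to O1; the 1,1-disubstituted C3=C4 alkene, allylic to the C2 stereocentre, takes boron on C4, which is then placed for six-ring closure. The same bromine first blocks C4a so that a Claisen rearrangement delivers the prenyl group to C8.
4. The bromophenol comes from phloroglucinol and ethyl 3-oxohexanoate (Pechmann), then 7-O-propargylation, 5-O-methylation, bromination, Lindlar reduction and aromatic Claisen rearrangement (coumarin C8 / O7 / C6 = chroman C4a / O1 / C8).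
5. Ring order: benzene ring (from phloroglucinol), then the temporary pyranone (Pechmann), then the dihydropyran of the target (key step, last ring closed); the pyranone is opened in the final step.

Key step: step 9

Assumption: the sense of induction of the CuH/DTBM-SEGPHOS reduction in step 10 is assigned by analogy only; the (S)-ligand is written, and its antipode would be used if a first run gave the (4S) lactone.

**Route**

Step 1
Reactants: 1 phloroglucinol (benzene-1,3,5-triol); 2 ethyl 3-oxohexanoate
Product: 3 5,7-dihydroxy-4-propyl-2H-chromen-2-one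
Conditions: conc. H2SO4, 0 °C → rt
Reagents that add atoms: none
Why: Pechmann condensation (transesterification, ring hydroxyalkylation, dehydration) builds the temporary pyranone ring, and the three ring positions of phloroglucinol are equivalent, so a single regioisomer should form.

Step 2
Reactants: 3 5,7-dihydroxy-4-propyl-2H-chromen-2-one; 4 3-chloro-3-methylbut-1-yne
Product: 5 5-hydroxy-7-[(2-methylbut-3-yn-2-yl)oxy]-4-propyl-2H-chromen-2-one
Conditions: K2CO3 (1.1 equiv), KI (cat.), acetone, 55 °C
Reagents that add atoms: none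
Why: Williamson-type etherification with the tertiary propargylic chloride should occur at the 7-OH, the more acidic hydroxyl (conjugated through C4a to the pyranone carbonyl) and the one not crowded by the peri 4-propyl group.

Step 3
Reactants: 5 5-hydroxy-7-[(2-methylbut-3-yn-2-yl)oxy]-4-propyl-2H-chromen-2-one
Product: 6 5-methoxy-7-[(2-methylbut-3-yn-2-yl)oxy]-4-propyl-2H-chromen-2-one
Conditions: MeI, K2CO3, DMF, rt
Reagents that add atoms: iodomethane, CI
Why: Williamson O-methylation of the remaining 5-OH installs the methoxy group of the target, the terminal alkyne not being deprotonated by carbonate.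

Step 4
Reactants: 6 5-methoxy-7-[(2-methylbut-3-yn-2-yl)oxy]-4-propyl-2H-chromen-2-one
Product: 7 8-bromo-5-methoxy-7-[(2-methylbut-3-yn-2-yl)oxy]-4-propyl-2H-chromen-2-one
Conditions: NBS (1.0 equiv), MeCN, 0 °C, dark
Reagents that add atoms: N-bromosuccinimide, O=C1CCC(=O)N1Br
Why: Electrophilic aromatic bromination should go to C8, which is para to the 5-OMe and ortho to O7, whereas C6 is shielded between the tert-alkoxy group and the 5-OMe methyl that the peri propyl group turns towards C6.

Step 5
Reactants: 7 8-bromo-5-methoxy-7-[(2-methylbut-3-yn-2-yl)oxy]-4-propyl-2H-chromen-2-one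
Product: 8 8-bromo-5-methoxy-7-[(2-methylbut-3-en-2-yl)oxy]-4-propyl-2H-chromen-2-one
Conditions: H2 (1 atm), Lindlar catalyst, quinoline, EtOAc, rt
Reagents that add atoms: none
Why: Lindlar semihydrogenation reduces the terminal alkyne to the alkene, and the poisoned catalyst should leave the aryl bromide and the coumarin C3=C4 bond untouched.

Step 6
Reactants: 8 8-bromo-5-methoxy-7-[(2-methylbut-3-en-2-yl)oxy]-4-propyl-2H-chromen-2-one
Product: 9 8-bromo-7-hydroxy-5-methoxy-6-(3-methylbut-2-en-1-yl)-4-propyl-2H-chromen-2-one
Conditions: PhNEt2, 120 °C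
Reagents that add atoms: none
Why: Aromatic Claisen [3,3] rearrangement of the 1,1-dimethylallyl ether followed by enolisation gives the 6-prenyl phenol, because C8 is blocked by bromine and only C6 can accept the allyl terminus.

Step 7
Reactants: 10 3-methylbut-3-en-2-one
Product: 11 (R)-3-methylbut-3-en-2-ol
Conditions: (S)-Me-CBS (10 mol%), catecholborane, toluene, −78 °C; aq. NaOH work-up
Reagents that add atoms: none
Why: Corey–Bakshi–Shibata reduction in which the isopropenyl group acts as the large substituent, so the (S)-oxazaborolidine should give the (R)-carbinol, while catecholborane at low temperature avoids hydroboration of the alkene.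

Step 8
Reactants: 9 8-bromo-7-hydroxy-5-methoxy-6-(3-methylbut-2-en-1-yl)-4-propyl-2H-chromen-2-one; 11 (R)-3-methylbut-3-en-2-ol
Product: 12 8-bromo-5-methoxy-7-{[(2S)-3-methylbut-3-en-2-yl]oxy}-6-(3-methylbut-2-en-1-yl)-4-propyl-2H-chromen-2-one
Conditions: PPh3, DIAD, THF (high concentration), sonication, 0 °C → rt
Reagents that add atoms: none
Why: Mitsunobu etherification, an SN2 displacement of the oxyphosphonium group by the acidic ortho-bromophenoxide with inversion, converts the (R)-alcohol into the (S)-configured aryl ether that becomes C2 of the chroman.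

Step 9
Reactants: 12 8-bromo-5-methoxy-7-{[(2S)-3-methylbut-3-en-2-yl]oxy}-6-(3-methylbut-2-en-1-yl)-4-propyl-2H-chromen-2-one
Product: 14 (8S,9R)-5-methoxy-8,9-dimethyl-6-(3-methylbut-2-en-1-yl)-4-propyl-9,10-dihydro-2H,8H-pyrano[2,3-f]chromen-2-one, via B-alkyl-9-BBN adduct 13 (not isolated)
Conditions: 9-BBN (1.3 equiv), THF, 0 °C → rt; then Pd(OAc)2 (5 mol%), SPhos (10 mol%), 3 M aq. K3PO4, 60 °C; dil. HCl work-up
Reagents that add atoms: none
Why: 9-BBN adds across the 1,1-disubstituted C3=C4 alkene (boron to terminal C4, hydrogen to C3), Pd(0)/SPhos inserts into the C4a–Br bond, and base-activated B-alkyl transmetalation followed by C(sp3)–C(sp2) reductive elimination joins C4 to C4a. The closest known reaction type is the one-pot 9-BBN hydroboration/intramolecular B-alkyl Suzuki–Miyaura cyclisation of ω-alkenyl aryl halides. The dihydropyran ring (O1, C2, C3, C4, C4a, C8a) closes by reductive elimination from a seven-membered oxapalladacycle, that is, a six-membered ring formed at the aryl carbon. C3 is set in the hydroboration by 1,2-induction from C2: with the C2–H eclipsing the alkene to avoid A1,3 strain, 9-BBN should attack anti to the C2 methyl, the anti sense known for 9-BBN additions to 1,1-disubstituted allylic ethers, which after closure is the trans (2S,3R)-dimethyl arrangement, while C2 is not touched. The step needs chemoselectivity for the 1,1-disubstituted alkene over the prenyl alkene and the coumarin enoate, which the bulk of 9-BBN should secure, and the ring-closure site is fixed because C4a carries the only halogen and C8 is already substituted.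

Step 10
Reactants: 14 (8S,9R)-5-methoxy-8,9-dimethyl-6-(3-methylbut-2-en-1-yl)-4-propyl-9,10-dihydro-2H,8H-pyrano[2,3-f]chromen-2-one
Product: 15 (4R,8S,9R)-5-methoxy-8,9-dimethyl-6-(3-methylbut-2-en-1-yl)-4-propyl-3,4,9,10-tetrahydro-2H,8H-pyrano[2,3-f]chromen-2-one
Conditions: Cu(OAc)2·H2O (5 mol%), (S)-DTBM-SEGPHOS (5.5 mol%), (EtO)2MeSiH (3 equiv), toluene, 0 °C → rt; then sat. aq. NH4Cl
Reagents that add atoms: none
Why: CuH-catalysed asymmetric conjugate reduction, in which the ligated copper hydride adds to C4 of the coumarin enoate from the face chosen by the bisphosphine and the resulting silyl ketene acetal gives the lactone on work-up, should set the (4R) centre under catalyst control while the isolated prenyl alkene stays inert.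

Step 11
Reactants: 15 (4R,8S,9R)-5-methoxy-8,9-dimethyl-6-(3-methylbut-2-en-1-yl)-4-propyl-3,4,9,10-tetrahydro-2H,8H-pyrano[2,3-f]chromen-2-one
Product: 16 (3R)-3-[(2S,3R)-5-hydroxy-7-methoxy-2,3-dimethyl-8-(3-methylbut-2-en-1-yl)-3,4-dihydro-2H-chromen-6-yl]hexanoic acid
Conditions: LiOH·H2O (3 equiv), THF/H2O, rt; then 1 M HCl to pH 4, 0 °C
Reagents that add atoms: water, O
Why: Saponification of the aryl ester (lactone) opens the temporary pyranone and releases the C5 phenol and the carboxylic acid without touching a stereocentre, and cold, mild acidification should limit relactonisation.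

**Compound list**

1 | phloroglucinol (benzene-1,3,5-triol) | Oc1cc(O)cc(O)c1 | starting material
2 | ethyl 3-oxohexanoate | CCCC(=O)CC(=O)OCC | starting material
3 | 5,7-dihydroxy-4-propyl-2H-chromen-2-one | CCCC1=CC(=O)Oc2cc(O)cc(O)c12 | intermediate
4 | 3-chloro-3-methylbut-1-yne | CC(C)(Cl)C#C | starting material
5 | 5-hydroxy-7-[(2-methylbut-3-yn-2-yl)oxy]-4-propyl-2H-chromen-2-one | CCCC1=CC(=O)Oc2cc(OC(C)(C)C#C)cc(O)c12 | intermediate
6 | 5-methoxy-7-[(2-methylbut-3-yn-2-yl)oxy]-4-propyl-2H-chromen-2-one | CCCC1=CC(=O)Oc2cc(OC(C)(C)C#C)cc(OC)c12 | intermediate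
7 | 8-bromo-5-methoxy-7-[(2-methylbut-3-yn-2-yl)oxy]-4-propyl-2H-chromen-2-one | CCCC1=CC(=O)Oc2c(Br)c(OC(C)(C)C#C)cc(OC)c12 | intermediate
8 | 8-bromo-5-methoxy-7-[(2-methylbut-3-en-2-yl)oxy]-4-propyl-2H-chromen-2-one | CCCC1=CC(=O)Oc2c(Br)c(OC(C)(C)C=C)cc(OC)c12 | intermediate
9 | 8-bromo-7-hydroxy-5-methoxy-6-(3-methylbut-2-en-1-yl)-4-propyl-2H-chromen-2-one | CCCC1=CC(=O)Oc2c(Br)c(O)c(CC=C(C)C)c(OC)c12 | intermediate
10 | 3-methylbut-3-en-2-one | CC(=O)C(C)=C | starting material
11 | (R)-3-methylbut-3-en-2-ol | C=C(C)[C@@H](C)O | intermediate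
12 | 8-bromo-5-methoxy-7-{[(2S)-3-methylbut-3-en-2-yl]oxy}-6-(3-methylbut-2-en-1-yl)-4-propyl-2H-chromen-2-one | CCCC1=CC(=O)Oc2c(Br)c(O[C@@H](C)C(C)=C)c(CC=C(C)C)c(OC)c12 | intermediate
13 | 8-bromo-7-{[(2S,3R)-4-(9-borabicyclo[3.3.1]nonan-9-yl)-3-methylbutan-2-yl]oxy}-5-methoxy-6-(3-methylbut-2-en-1-yl)-4-propyl-2H-chromen-2-one (B-alkyl-9-BBN adduct) | CCCC1=CC(=O)Oc2c(Br)c(O[C@@H](C)[C@H](C)CB3C4CCCC3CCC4)c(CC=C(C)C)c(OC)c12 | intermediate (not isolated)
14 | (8S,9R)-5-methoxy-8,9-dimethyl-6-(3-methylbut-2-en-1-yl)-4-propyl-9,10-dihydro-2H,8H-pyrano[2,3-f]chromen-2-one | O=C1C=C(CCC)c2c(OC)c(CC=C(C)C)c3O[C@@H](C)[C@H](C)Cc3c2O1 | intermediate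
15 | (4R,8S,9R)-5-methoxy-8,9-dimethyl-6-(3-methylbut-2-en-1-yl)-4-propyl-3,4,9,10-tetrahydro-2H,8H-pyrano[2,3-f]chromen-2-one | CCC[C@@H]1CC(=O)Oc2c1c(OC)c(CC=C(C)C)c1O[C@@H](C)[C@H](C)Cc21 | intermediate
16 | (3R)-3-[(2S,3R)-5-hydroxy-7-methoxy-2,3-dimethyl-8-(3-methylbut-2-en-1-yl)-3,4-dihydro-2H-chromen-6-yl]hexanoic acid | CCC[C@H](CC(=O)O)c1c(O)c2c(c(CC=C(C)C)c1OC)O[C@@H](C)[C@H](C)C2 | target

**Step count and risks**

Total step count: 11. Longest linear sequence: 10 steps (steps 1–6 and 8–11; step 7 is the side branch).

Steps most likely to fail: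

1. Step 9 (key step). What may go wrong: poor facial selectivity in the hydroboration, or slow oxidative addition at the doubly ortho-oxygenated C–Br bond so that protodeboronation of the alkylborane overtakes ring closure. The fallback sets out from 12 and comes back to the route at 14. Hydroboration of 12 with 9-BBN and oxidative work-up (NaBO3·4H2O) would give the primary alcohol 8-bromo-7-{[(2S,3R)-4-hydroxy-3-methylbutan-2-yl]oxy}-5-methoxy-6-(3-methylbut-2-en-1-yl)-4-propyl-2H-chromen-2-one F1, at which stage a minor diastereomer can be removed by chromatography. An Appel reaction (I2, PPh3, imidazole, CH2Cl2) would then give the iodide 8-bromo-7-{[(2S,3S)-4-iodo-3-methylbutan-2-yl]oxy}-5-methoxy-6-(3-methylbut-2-en-1-yl)-4-propyl-2H-chromen-2-one F2. A nickel-catalysed intramolecular reductive cross-electrophile coupling of the aryl bromide with the primary iodide (NiBr2·glyme, 4,4′-di-tert-butyl-2,2′-bipyridine, Zn, DMA, 60 °C) would close the C4–C4a bond to give 14.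

2. Step 8. What may go wrong: low conversion at the doubly ortho-substituted phenol, or SN2′ attack and elimination of the activated allylic alcohol, with loss of yield and enantiopurity. The fallback sets out from 9 and comes back to the route at 12. It is a palladium-catalysed asymmetric allylic etherification (Tsuji–Trost type) of 9 with the achiral carbonate (E)-2-methylbut-2-en-1-yl methyl carbonate F3, made from commercial (E)-2-methylbut-2-en-1-ol and methyl chloroformate. With Pd2(dba)3·CHCl3 and the enantiomer of the DACH-phenyl bis(diphenylphosphinobenzamide) ligand that favours the (S)-ether (CH2Cl2, rt), the phenoxide should attack the more substituted terminus of the 1,2-dimethylallyl palladium complex and give the branched ether 12 without a preformed chiral alcohol.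

3. Step 10. What may go wrong: slow or poorly face-selective hydride transfer to the hindered β,β-disubstituted enoate next to the peri 5-OMe, or further reduction of the lactone. The fallback sets out from 14 and comes back to the route at 15. Non-selective conjugate reduction with L-Selectride (THF, −78 °C) would give 15 together with its C4 epimer (4S,8S,9R)-5-methoxy-8,9-dimethyl-6-(3-methylbut-2-en-1-yl)-4-propyl-3,4,9,10-tetrahydro-2H,8H-pyrano[2,3-f]chromen-2-one F4. The two are diastereomers because C8 and C9 are already fixed, so 15 would be obtained by chromatographic separation and taken into step 11.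

Further compounds
F1 | step 9 | 8-bromo-7-{[(2S,3R)-4-hydroxy-3-methylbutan-2-yl]oxy}-5-methoxy-6-(3-methylbut-2-en-1-yl)-4-propyl-2H-chromen-2-one | CCCC1=CC(=O)Oc2c(Br)c(O[C@@H](C)[C@H](C)CO)c(CC=C(C)C)c(OC)c12
F2 | step 9 | 8-bromo-7-{[(2S,3S)-4-iodo-3-methylbutan-2-yl]oxy}-5-methoxy-6-(3-methylbut-2-en-1-yl)-4-propyl-2H-chromen-2-one | CCCC1=CC(=O)Oc2c(Br)c(O[C@@H](C)[C@H](C)CI)c(CC=C(C)C)c(OC)c12
F3 | step 8 | (E)-2-methylbut-2-en-1-yl methyl carbonate | C/C=C(\C)COC(=O)OC
F4 | step 10 | (4S,8S,9R)-5-methoxy-8,9-dimethyl-6-(3-methylbut-2-en-1-yl)-4-propyl-3,4,9,10-tetrahydro-2H,8H-pyrano[2,3-f]chromen-2-one | CCC[C@H]1CC(=O)Oc2c1c(OC)c(CC=C(C)C)c1O[C@@H](C)[C@H](C)Cc21
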